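(All constants are those of an exercise, and the outcome is calculated.)

Colleague, you want a quick number for this flask, and your hunch is that the slow dissolving of E holds it back; here is what I take from it.

E 20 mM; G 40 µM; time 8.0 min

    Q + J → L + X (k1 = 1.99 × 10⁶ /M/s)
    2 L → L2 (k2 = 3.0 × 10⁶ /M/s)
    Q + L → X + L, rate k3*[L]*[Q] (k3 = 29500 /M/s)
    G → 2 J (k4 = 1.27 × 10⁻⁴ /s)
    E ⇌ Q, rate k5*(cs5 - [Q]) while solid is left; crystals form when [Q] > cs5 (cs5 = 9.3 mM, k5 = 0.0273 /s)

- X at 8.0 min, in percent of the E charged
- the change that raises the amount of X at 8.0 min, in percent of the E charged most ("none" if none brings more than 2 percentage points) (delta / epsilon / none)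
- amount of X at 8.0 min, in percent of the E charged, after delta

- delta: doubling the solubility in step 5, all else as stated
- epsilon: doubling the dissolution coefficient of step 5, all else as stated

- where a step has two of a species, its rate is k times that concentration squared, and two are used at each turn
- given per volume of solution although it is solid: E
- at the start none of E is in solution
- run time (flask): 8.0 min

1. I steady the radical first. Each G gives two J and each J becomes L, so L is made at twice the decay rate of G and lost in pairs. Balancing the two gives 4.12 × 10⁻⁵ mM of L, reached in about 4.05 s, far shorter than the run.

2. The chain step multiplied by that level gives 0.00121 /s. This is the chain rate constant: the pseudo-first-order constant at which Q becomes X.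

3. Against your hunch, the dissolving time of 36.6 s is far shorter than the chain time of 13.7 min. So Q sits just below solubility, at 8.90 mM, where dissolving balances the chain.

4. X then grows steadily from one dissolving time on, which gives 24.0%. Q plus X comes to 13.7 mM, less than the 20 mM charged, so solid is left at the end.

5. Delta lifts solubility to 18.6 mM, close to the charge. I roughly take the charge as dissolved after one dissolving time and let it decay at the chain rate constant, which gives 41.6%. Epsilon shortens the lag and raises Q slightly. My pick is delta.

The forecast says 23.7%, delta and 40.8%, on the ground that “the run is solubility-limited”. Its two yields stand slightly below mine.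

The simulation gives 23.7%, and delta adds 17 percentage points against 1.4 points for epsilon, reaching 40.9%. In this flask the half-life of Q by the chain step reads 9.5 min at 0.789 min, beside 9.55 min from the chain rate constant and far longer than the dissolving time, and at 8.00 min Q stands at 44.6% of the charge with solid E at 31.7%. For the neighbour flask with 0.16 mM of G, I reckon a chain rate constant of 0.00243 /s, twice the one I reckoned for this flask, and that neighbour gives 45.7% of X.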